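The runs were computed with made-up constants, and the scatter is random.

Reckon this flask in reciprocal minutes: the chance per minute that one molecule of electrophile becomes product.

| flask | electrophile | nucleophile | free base | remark | time |
|---|---|---|---|---|---|
| birch | 0.25 M (fed, over 12 min) | 3.8 equiv | 1 equiv | run made earlier |  |
| flask | 0.25 M (fed, over 12 min) | 2.50 equiv | 1.00 equiv |  | 50 min |
- birch (time / min: electrophile / %, product / %): 4.00: 33, 2; 8.00: 47, 7; 12.0: 70, 9; 15.0: 64, 14

(standard deviation of a reading: 2 percentage points)
- what has gone from electrophile into another species counts as reacted, even if it can come back
- percentages count the whole charge, also what has not yet gone in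
- the earlier runs do not show how much of nucleophile is bound; that part of a forecast is a guess
- part of the electrophile that has reacted at 50 min
- share of the unused nucleophile that is free and not bound as protonated nucleophile, at 50 min

Start from the birch run and let product form at a constant times c(electrophile). The area under the electrophile readings up to 15.0 min is 6.61 min of whole charge, so the 14% of product read then gives 0.0212 min⁻¹. Scale this to the nucleophile of this flask, as for a pseudo-first-order step, which gives 0.0139 min⁻¹.

But the birch balance has a gap: at 12.0 min, with the feed finished, electrophile is 76.9% of what is not yet product. Assume that the unseen rest cannot react, so one molecule faces the fork to product for that share of its time. An average molecule enters at 6.00 min and has 44.0 min to go, so the reacted part comes to 52.0%.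

The weak link is that share, so reforge it from the later reading, 74.4%. This gives, as a reading that carries the scatter of the birch run, the pool constant, the chance per minute that a molecule not yet product becomes product, 0.0104 min⁻¹. The pool left in this flask at 50 min is 63.4%, and I commit to 52.8% reacted. Product near 36.6% of the charge stays below the 1.00 equiv of free base, so guess that the nucleophile stays free.

The forecast stands at 72% and 90%: “Most nucleophile stays free, but this is a guess”.

The flask gives 53.4% reacted and >99.9% free, with product at 30.6%, less than the 36.6% that the pool constant gave.

    electrophile ⇌ dormant form (K = 0.470, k = 0.00150 s⁻¹)
    acid set free + free base ⇌ salt of the base, settled at all times (K = 2.20 × 10⁵ L mol⁻¹)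
    electrophile + nucleophile → acid set free + product (k = 3.40 × 10⁻⁴ L mol⁻¹ s⁻¹)
    nucleophile + acid set free ⇌ protonated nucleophile, settled at all times (K = 21.0 L mol⁻¹)

At 24.3 min the flask uses electrophile for product at 0.13 of the forward rate of its loss to the dormant form. The half-life of electrophile by that forward step alone, 7.7 min at 50.0 min, is short against the time of the flask, and the dormant form then holds 22.8% of the charge.

For the neighbour with 1.50 equiv of nucleophile, the pool constant scales to 0.00622 min⁻¹, which gives 43.4% reacted. That neighbour computes to 45.8%, with product at 19.7%.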